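## Retrosynthetic overview
1. Gravicycle ⇐ its tri-O-benzyl ether ⇐ (alkene saturation) a 22-membered (R,E)-1-arylallyl alcohol.
2. Key disconnection: the C1(carbinol)–C2 bond. One catalytic asymmetric alkenylzinc-to-ArCHO addition closes the macrocycle and sets C1 in the same step, so there is no RCM, no macro-Ullmann and no ketone reduction.
3. The acyclic ω-alkynyl benzaldehyde ⇐ intermolecular Ullmann etherification of a ring-A phenol with a 4-bromo-3,5-bis(benzyloxy)benzaldehyde (ring B).
4. The ring-A phenol ⇐ B-alkyl Suzuki coupling of 3-(benzyloxy)-5-bromophenol with a C13 TIPS-enyne (11-bromoundecene + TIPS-acetylene).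
5. Ring order: both arenes are purchased. The macrocycle is the only ring formed, and it forms together with the stereocentre.

Assumptions: the SMILES stereocentre reads as (R) (OH > aryl > CH2 > H) and the tether is CH(OH) + 13 CH2. (2R)-(+)-DAIB is treated as a purchasable catalytic ligand. Locants: C1 = carbinol carbon, C14 = benzylic CH2 on ring A.

## Route

**Step 1**
Reactants: 1 (triisopropylsilyl)acetylene; 2 11-bromoundec-1-ene
Product: 3 triisopropyl(tridec-12-en-1-yn-1-yl)silane
Conditions: n-BuLi, THF, −78 → 0 °C; then 2, DMPU, 0 → 60 °C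
Reagents that add atoms: none (both partners are listed reactants)
Why: This is an SN2 alkylation of a lithium acetylide with a primary bromide, and the TIPS cap later shields the alkyne from 9-BBN, Pd and Cu.

**Step 2**
Reactants: 4 3,5-dibromophenol
Product: 5 1-(benzyloxy)-3,5-dibromobenzene
Conditions: BnBr, K2CO3, DMF, rt
Reagents that add atoms: benzyl bromide, BrCc1ccccc1
Why: This is a Williamson ether synthesis on an acidic, unhindered phenol.

**Step 3**
Reactants: 5
Product: 6 3-(benzyloxy)-5-bromophenol
Conditions: n-BuLi (1.0 equiv), Et2O, −78 °C; B(OMe)3, −78 °C → rt; 30% H2O2, aq NaOH, 0 °C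
Reagents that add atoms: hydrogen peroxide, OO
Why: Br/Li exchange stops at the monolithio stage, so this lithiation–borylation–oxidation desymmetrises 5 non-statistically, and the OBn group is inert at −78 °C.

**Step 4**
Reactants: 3; 6
Product: 7 3-(benzyloxy)-5-[13-(triisopropylsilyl)tridec-12-yn-1-yl]phenol
Conditions: 3, 9-BBN (1.0 equiv), THF, 0 °C → rt; then 6, Pd(dppf)Cl2 (5 mol %), aq K3PO4 (4 equiv), THF/DMF, 60 °C
Reagents that add atoms: none
Why: 9-BBN hydroborates the terminal alkene anti-Markovnikov while the TIPS-alkyne is too hindered to react, and the following B-alkyl Suzuki–Miyaura coupling tolerates the free phenol because extra base is present.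

**Step 5**
Reactants: 8 4-bromo-3,5-dimethoxybenzaldehyde
Product: 9 4-bromo-3,5-dihydroxybenzaldehyde
Conditions: BBr3 (3 equiv), CH2Cl2, −78 °C → rt; H2O
Reagents that add atoms: none
Why: BBr3 cleaves the aryl methyl ethers before any alkyne or stereocentre exists, and aqueous work-up regenerates the aldehyde.

**Step 6**
Reactants: 9
Product: 10 3,5-bis(benzyloxy)-4-bromobenzaldehyde
Conditions: BnBr (2.3 equiv), K2CO3, DMF, 40 °C
Reagents that add atoms: benzyl bromide, BrCc1ccccc1
Why: This is a double Williamson etherification, and the aldehyde is non-enolisable and inert to carbonate.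

**Step 7**
Reactants: 7; 10
Product: 11 3,5-bis(benzyloxy)-4-{3-(benzyloxy)-5-[13-(triisopropylsilyl)tridec-12-yn-1-yl]phenoxy}benzaldehyde
Conditions: CuI (20 mol %), picolinic acid (40 mol %), K3PO4, 4 Å MS, DMSO, 95 °C, Ar
Reagents that add atoms: none
Why: In this ligand-accelerated Ullmann diaryl ether synthesis the C–Br bond is activated by the para-CHO, the phenol is unhindered and electron-rich, the picolinic acid system suits ortho-substituted partners, and TIPS blocks Cu-acetylide side reactions.

**Step 8**
Reactants: 11
Product: 12 3,5-bis(benzyloxy)-4-[3-(benzyloxy)-5-(tridec-12-yn-1-yl)phenoxy]benzaldehyde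
Conditions: TBAF (1.5 equiv), THF containing 2% H2O, 0 °C → rt
Reagents that add atoms: none
Why: Fluoride cleaves the C(sp)–Si bond, and the added water protonates the acetylide before it can add to the aldehyde.

**Step 9 (key step)**
Reactants: 12
Product: 13 (1R,2E)-tri-O-benzyl-2,3-didehydrogravicycle. This is the 22-membered diaryl ether cyclophane in which ring B C1' carries (R)-CH(OH)–CH=CH(E)–(CH2)11– joined to ring A.
Conditions: Cy2BH (1.05 equiv, fresh from cyclohexene/BH3·SMe2), toluene, 0 °C, 1.5 h; then syringe pump (8 h) into Et2Zn (2.5 equiv), (2R)-(+)-DAIB (10 mol %), toluene, 0 °C (final ~3 mM); aq NH4Cl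
Reagents that add atoms: none
Why: This is an Oppolzer-type macrocyclisation in which Cy2BH hydroborates the terminal alkyne faster than it reduces ArCHO, B→Zn exchange gives an (E)-alkenyl(ethyl)zinc, and the (+)-DAIB–Zn chelate delivers the alkenyl group intramolecularly to the Re face of the aldehyde (mirror of the known (−)-DAIB → Si face → (S) sense) to give (R), since OH > aryl > alkenyl > H.

**Step 10**
Reactants: 13
Product: 14 (R)-tri-O-benzylgravicycle (saturated macrocycle)
Conditions: 2-nitrobenzenesulfonylhydrazide (NBSH, 10 equiv in portions), Et3N, CH2Cl2, rt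
Reagents that add atoms: none
Why: Diimide reduction transfers H2 in a concerted syn fashion to the unhindered E-alkene, avoiding the π-allyl and ionisation pathways that could hydrogenolyse, transpose or racemise the allylic/benzylic carbinol, while Et3N buffers the sulfinic acid and the Bn ethers are untouched.

**Step 11**
Reactants: 14
Product: 15 (R)-gravicycle
Conditions: H2 (1 atm), 10% Pd/C, solid NaHCO3, EtOAc/EtOH, rt; stop at full conversion
Reagents that add atoms: none
Why: In this catalytic hydrogenolysis the phenolic benzyl ethers cleave much faster than a free secondary benzylic alcohol under buffered neutral conditions, so C1 stays (R).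

## Compound list
| No. | Name | SMILES | Role |
|---|---|---|---|
| 1 | (triisopropylsilyl)acetylene | C#C[Si](C(C)C)(C(C)C)C(C)C | starting material |
| 2 | 11-bromoundec-1-ene | C=CCCCCCCCCCBr | starting material |
| 3 | triisopropyl(tridec-12-en-1-yn-1-yl)silane | C=CCCCCCCCCCC#C[Si](C(C)C)(C(C)C)C(C)C | intermediate |
| 4 | 3,5-dibromophenol | Oc1cc(Br)cc(Br)c1 | starting material |
| 5 | 1-(benzyloxy)-3,5-dibromobenzene | Brc1cc(Br)cc(OCc2ccccc2)c1 | intermediate |
| 6 | 3-(benzyloxy)-5-bromophenol | Oc1cc(Br)cc(OCc2ccccc2)c1 | intermediate |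
| 7 | 3-(benzyloxy)-5-[13-(TIPS)tridec-12-yn-1-yl]phenol | Oc1cc(OCc2ccccc2)cc(CCCCCCCCCCCC#C[Si](C(C)C)(C(C)C)C(C)C)c1 | intermediate |
| 8 | 4-bromo-3,5-dimethoxybenzaldehyde | O=Cc1cc(OC)c(Br)c(OC)c1 | starting material |
| 9 | 4-bromo-3,5-dihydroxybenzaldehyde | O=Cc1cc(O)c(Br)c(O)c1 | intermediate |
| 10 | 3,5-bis(benzyloxy)-4-bromobenzaldehyde | O=Cc1cc(OCc2ccccc2)c(Br)c(OCc2ccccc2)c1 | intermediate |
| 11 | TIPS-alkynyl diaryl ether aldehyde | O=Cc1cc(OCc2ccccc2)c(Oc2cc(OCc3ccccc3)cc(CCCCCCCCCCCC#C[Si](C(C)C)(C(C)C)C(C)C)c2)c(OCc2ccccc2)c1 | intermediate |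
| 12 | terminal alkynyl diaryl ether aldehyde | O=Cc1cc(OCc2ccccc2)c(Oc2cc(OCc3ccccc3)cc(CCCCCCCCCCCC#C)c2)c(OCc2ccccc2)c1 | intermediate |
| 13 | (1R,2E)-tri-O-benzyl-2,3-didehydrogravicycle | c1ccccc1COc1cc2cc(c1)Oc1c(OCc3ccccc3)cc(cc1OCc1ccccc1)[C@H](O)/C=C/CCCCCCCCCCC2 | intermediate |
| 14 | (R)-tri-O-benzylgravicycle | c1ccccc1COc1cc2cc(c1)Oc1c(OCc3ccccc3)cc(cc1OCc1ccccc1)[C@H](O)CCCCCCCCCCCCC2 | intermediate |
| 15 | (R)-gravicycle | Oc1cc2cc(c1)Oc1c(O)cc(cc1O)[C@H](O)CCCCCCCCCCCCC2 | target |

## Summary
Total steps: 11. Longest linear sequence: 8 (steps 2, 3, 4, 7, 8, 9, 10, 11).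

Steps most likely to fail, each with one fallback:
1. **Step 9.** Risks are oligomerisation, competing ethyl transfer, aldehyde reduction by Cy2BH, and eroded ee.
   - Fallback: form C1–C2 intermolecularly using the same Cy2BH/Et2Zn/(+)-DAIB addition. The partners are the desilylated, phenol-protected ring-A alkyne and bromoaldehyde 10.
   - Then reduce with diimide, protect the carbinol as its TBS ether, free the phenol, and close the ring at the diaryl ether by high-dilution intramolecular Ullmann coupling.
2. **Step 7.** The di-ortho-benzyloxy aryl bromide may couple sluggishly or undergo hydrodebromination.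
   - Fallback: reverse the polarity. Convert 10 to 3,5-bis(benzyloxy)-4-hydroxybenzaldehyde by borylation/oxidation.
   - O-arylate it without metal using a ring-A aryl(mesityl)iodonium salt, made from the boronic acid available at step 3. This chemistry tolerates 2,6-disubstituted phenols.
3. **Step 11.** The risks are benzylic C–OH hydrogenolysis or loss of ee.
   - Fallback: exchange the protecting groups before the stereocentre exists. The sequence is 11 → BCl3/pentamethylbenzene (−78 °C) → TBAF → TBSCl/imidazole, giving the tris-TBS alkynal.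
   - The endgame then becomes macrocyclisation, diimide, and TBAF/AcOH, so the carbinol never meets Pd/H2.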